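**Retrosynthetic overview**
1. The C8 methacrylate C–O bond is made last, from the macrocyclic C8 alcohol.
2. The ten-membered carbocycle (third ring) is closed at C7–C8 by a Nozaki–Hiyama/Barbier allylation of a 3-(bromomethyl)butenolide onto the C8 aldehyde; this also creates the α-methylene lactone and sets C7 and C8.
3. The butenolide (second ring, C6) comes from an asymmetric Nozaki–Hiyama–Kishi coupling/lactonisation of a C6 enal with a β-iodoacrylate.
4. The 3(2H)-furanone (first ring, key step) is formed by C–O bond formation: a CO2-relayed cycloisomerisation of a 4-hydroxy-2-yn-1-one, itself assembled by carbonylative Sonogashira union (C3 from CO) of a Z-vinyl iodide and a tertiary propargylic alcohol.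
5. C10 is set by Sharpless epoxidation and reductive opening of a C6 enynol; C4–C6 and C15 come from but-2-yne-1,4-diol. Ring order: furanone, then butenolide, then ten-membered ring.

Assumption: germacranolide numbering is used (C1 ring ketone; C2=C3 furanone alkene with the ring oxygen between C3 and C10; C4=C5 Z-alkene with C15 acetoxymethyl on C4; C6 lactone carbinol; C7; C8 ester carbinol; C9 CH2; C10 quaternary carbon with C14 methyl; C11=C13 exocyclic methylene; C12 lactone carbonyl), and the target is (6R,7R,8S,10R).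

**Step 1**
Reactants: 1 (Z)-3-methylpent-2-en-4-yn-1-ol
Product: 2 [(2R,3S)-3-ethynyl-3-methyloxiran-2-yl]methanol
Conditions: Ti(OiPr)4 (10 mol%), D-(−)-DIPT (12 mol%), t-BuOOH, 4 Å MS, CH2Cl2, −20 °C
Reagents that add atoms: tert-butyl hydroperoxide CC(C)(C)OO
Why: Sharpless asymmetric epoxidation of the trisubstituted allylic alcohol, in which the D-tartrate delivers oxygen to one face only and so fixes the future C10 (3S in the epoxide; the 2R centre is removed in step 2).

**Step 2**
Reactants: 2 [(2R,3S)-3-ethynyl-3-methyloxiran-2-yl]methanol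
Product: 3 (3R)-3-methylpent-4-yne-1,3-diol
Conditions: NaAlH2(OCH2CH2OMe)2 (2.2 equiv), THF, −20 to 0 °C; aq. potassium sodium tartrate
Reagents that add atoms: none
Why: Alkoxide-directed hydride delivery (Red-Al reduction of a 2,3-epoxy alcohol) opens the epoxide at C2 only because C3 is fully substituted, so the tertiary C–O bond is untouched (the descriptor becomes R by priority change alone), and the low temperature avoids hydroalumination of the alkyne.

**Step 3**
Reactants: 3 (3R)-3-methylpent-4-yne-1,3-diol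
Product: 5 (3R)-5,5-dimethoxy-3-methylpent-1-yn-3-ol, via hydroxy aldehyde 4 (not isolated)
Conditions: TEMPO (10 mol%), PhI(OAc)2, CH2Cl2, rt; then HC(OMe)3, PPTS (cat.), rt
Reagents that add atoms: trimethyl orthoformate COC(OC)OC
Why: Oxoammonium (TEMPO/PhI(OAc)2) oxidation takes the primary alcohol selectively over the tertiary one, and the sensitive β-hydroxy aldehyde is trapped at once by acid-catalysed acetalisation, masking C8.

**Step 4**
Reactants: 6 but-2-yne-1,4-diol
Product: 7 4-hydroxybut-2-yn-1-yl acetate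
Conditions: Ac2O (0.9 equiv), pyridine, CH2Cl2, 0 °C
Reagents that add atoms: acetic anhydride CC(=O)OC(C)=O
Why: Statistical mono-acetylation (nucleophilic acyl substitution) of the symmetric diol with a deficit of anhydride installs the C15 acetate that is carried to the end, and unreacted diol is recycled.

**Step 5**
Reactants: 7 4-hydroxybut-2-yn-1-yl acetate
Product: 8 4-oxobut-2-yn-1-yl acetate
Conditions: activated MnO2, CH2Cl2, rt
Reagents that add atoms: none
Why: MnO2 oxidation of a propargylic alcohol gives the ynal without touching the acetate.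

**Step 6**
Reactants: 8 4-oxobut-2-yn-1-yl acetate
Product: 9 (2Z)-2-iodo-4-oxobut-2-en-1-yl acetate
Conditions: NaI, AcOH, rt
Reagents that add atoms: sodium iodide [Na+].[I-]
Why: Conjugate addition of iodide to the ynal with anti protonation (NaI/AcOH hydroiodination) gives the Z-β-iodoenal, placing iodine cis to the formyl group, which is the C3/C6 cis relationship of the ring alkene.

**Step 7**
Reactants: 5 (3R)-5,5-dimethoxy-3-methylpent-1-yn-3-ol; 9 (2Z)-2-iodo-4-oxobut-2-en-1-yl acetate
Product: 10 (2Z,6R)-6-hydroxy-8,8-dimethoxy-6-methyl-3-oxo-2-(2-oxoethylidene)oct-4-yn-1-yl acetate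
Conditions: PdCl2(PPh3)2 (3 mol%), CuI (3 mol%), Et3N (2 equiv), CO (5 bar), THF, rt
Reagents that add atoms: carbon monoxide [C-]#[O+]
Why: Carbonylative Sonogashira coupling (oxidative addition at the vinyl iodide, CO insertion, alkynyl transfer) joins the two halves through the new carbonyl carbon C3 with retention of the Z-alkene and leaves the tertiary alcohol and both stereo-elements untouched.

**Step 8**
Reactants: 10 (2Z,6R)-6-hydroxy-8,8-dimethoxy-6-methyl-3-oxo-2-(2-oxoethylidene)oct-4-yn-1-yl acetate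
Product: 13 (2Z)-2-[(5R)-5-(2,2-dimethoxyethyl)-5-methyl-4-oxo-4,5-dihydrofuran-2-yl]-4-oxobut-2-en-1-yl acetate, via Z-alkylidene cyclic carbonate 11 (not isolated), via hydroxy 1,3-diketone 12 (not isolated)
Conditions: AgOAc (5 mol%), Et3N (20 mol%), CO2 (1 atm), MeCN–H2O (100:1), rt; then SiO2, CH2Cl2
Reagents that add atoms: carbon dioxide O=C=O
Why: Proposed new method: the tertiary hydroxyl is carboxylated by CO2 and the carbonate oxygen adds 5-exo-dig (anti) to the silver-activated ynone at C1, which is also its Michael position, to give the cyclic carbonate, whose vinylogous acyl carbonate is hydrolysed with loss of CO2 to the hydroxy 1,3-diketone that closes through the C10 oxygen onto C3 and dehydrates to the 3(2H)-furanone, a net isomerisation under near-neutral conditions that spares the acetal, the enal and the C10 stereocentre; the closest known reaction types are the silver-catalysed carboxylative cyclisation of propargylic alcohols with CO2 to alkylidene carbonates (and their hydrolysis to α-hydroxy ketones) and the amine- or mercury-mediated hydration–cyclodehydration of 4-hydroxy-2-ynones to 3(2H)-furanones.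

**Step 9**
Reactants: 14 methyl prop-2-ynoate
Product: 15 methyl (2Z)-2-(hydroxymethyl)-3-iodoprop-2-enoate
Conditions: MgI2, (CH2O)n, CH2Cl2, 0 °C to rt
Reagents that add atoms: formaldehyde (from paraformaldehyde) C=O; magnesium iodide [Mg+2].[I-].[I-]
Why: Iodide adds to the propiolate and the β-iodo allenolate is trapped by formaldehyde (MgI2-mediated iodo-aldol, a β-iodo Morita–Baylis–Hillman reaction), giving the Z-isomer with iodine cis to the ester as needed for later lactonisation.

**Step 10**
Reactants: 13 (2Z)-2-[(5R)-5-(2,2-dimethoxyethyl)-5-methyl-4-oxo-4,5-dihydrofuran-2-yl]-4-oxobut-2-en-1-yl acetate; 15 methyl (2Z)-2-(hydroxymethyl)-3-iodoprop-2-enoate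
Product: 17 (2Z)-2-[(5R)-5-(2,2-dimethoxyethyl)-5-methyl-4-oxo-4,5-dihydrofuran-2-yl]-3-[(2R)-4-(hydroxymethyl)-5-oxo-2,5-dihydrofuran-2-yl]prop-2-en-1-yl acetate, via cis hydroxy ester 16 (not isolated)
Conditions: CrCl2 (10 mol%), Kishi-type chiral oxazoline–sulfonamide ligand (11 mol%, enantiomer directing Si-face addition), NiCl2 (2 mol%), Mn, Cp2ZrCl2, LiCl, MeCN, rt
Reagents that add atoms: none
Why: Catalytic asymmetric Nozaki–Hiyama–Kishi coupling in which the alkenylchromium formed from 15 with retention of geometry adds to the Si face of the C6 aldehyde under ligand control (sets 6R, the remote C10 centre having no influence), and the cis hydroxy ester lactonises spontaneously to the butenolide.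

**Step 11**
Reactants: 17 (2Z)-2-[(5R)-5-(2,2-dimethoxyethyl)-5-methyl-4-oxo-4,5-dihydrofuran-2-yl]-3-[(2R)-4-(hydroxymethyl)-5-oxo-2,5-dihydrofuran-2-yl]prop-2-en-1-yl acetate
Product: 18 (2Z)-3-[(2R)-4-(bromomethyl)-5-oxo-2,5-dihydrofuran-2-yl]-2-[(5R)-5-(2,2-dimethoxyethyl)-5-methyl-4-oxo-4,5-dihydrofuran-2-yl]prop-2-en-1-yl acetate
Conditions: CBr4, PPh3, 2,6-lutidine, CH2Cl2, 0 °C
Reagents that add atoms: carbon tetrabromide BrC(Br)(Br)Br
Why: Appel reaction converts the primary allylic alcohol into the bromide under near-neutral conditions that spare the acetal, the acetate and the base-sensitive C6–H of the butenolide.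

**Step 12**
Reactants: 18 (2Z)-3-[(2R)-4-(bromomethyl)-5-oxo-2,5-dihydrofuran-2-yl]-2-[(5R)-5-(2,2-dimethoxyethyl)-5-methyl-4-oxo-4,5-dihydrofuran-2-yl]prop-2-en-1-yl acetate
Product: 20 (6R,7R,8S,10R)-15-acetoxy-8-hydroxy-1-oxo-3,10-epoxygermacra-2,4Z,11(13)-trien-12,6-olide, via bromo aldehyde 19 (not isolated)
Conditions: TFA–H2O (9:1), CH2Cl2, 0 °C; then CrCl2 (6 equiv), THF (0.003 M), rt
Reagents that add atoms: water O
Why: Acid hydrolysis frees the C8 aldehyde and a Nozaki–Hiyama (Barbier-type) allylation closes the ten-membered ring, the allylchromium attacking through C7 with allyl transposition (regenerating the exocyclic methylene) in a chair transition state on the butenolide face opposite the C5 substituent (trans-lactone, 7R) with the aldehyde chain equatorial (8S).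

**Step 13**
Reactants: 20 (6R,7R,8S,10R)-15-acetoxy-8-hydroxy-1-oxo-3,10-epoxygermacra-2,4Z,11(13)-trien-12,6-olide
Product: 21 (6R,7R,8S,10R)-15-acetoxy-8-(2-methylprop-2-enoyloxy)-1-oxo-3,10-epoxygermacra-2,4Z,11(13)-trien-12,6-olide
Conditions: methacrylic anhydride, Et3N, DMAP (cat.), CH2Cl2, 0 °C
Reagents that add atoms: methacrylic anhydride C=C(C)C(=O)OC(=O)C(C)=C
Why: DMAP-catalysed acylation (Steglich-type esterification with the anhydride) of the C8 alcohol forms the last C–O bond with retention and is fast enough at 0 °C to outrun lactone migration.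

**Compound list**
1 | (Z)-3-methylpent-2-en-4-yn-1-ol | C#C/C(C)=C\CO | starting material
2 | [(2R,3S)-3-ethynyl-3-methyloxiran-2-yl]methanol | OC[C@H]1O[C@@]1(C)C#C | intermediate
3 | (3R)-3-methylpent-4-yne-1,3-diol | OCC[C@@](C)(O)C#C | intermediate
4 | (3R)-3-hydroxy-3-methylpent-4-ynal | O=CC[C@@](C)(O)C#C | intermediate
5 | (3R)-5,5-dimethoxy-3-methylpent-1-yn-3-ol | COC(OC)C[C@@](C)(O)C#C | intermediate
6 | but-2-yne-1,4-diol | OCC#CCO | starting material
7 | 4-hydroxybut-2-yn-1-yl acetate | CC(=O)OCC#CCO | intermediate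
8 | 4-oxobut-2-yn-1-yl acetate | CC(=O)OCC#CC=O | intermediate
9 | (2Z)-2-iodo-4-oxobut-2-en-1-yl acetate | CC(=O)OC/C(I)=C/C=O | intermediate
10 | (2Z,6R)-6-hydroxy-8,8-dimethoxy-6-methyl-3-oxo-2-(2-oxoethylidene)oct-4-yn-1-yl acetate | COC(OC)C[C@@](C)(O)C#CC(=O)/C(COC(C)=O)=C\C=O | intermediate
11 | (4R,5Z)-5-[(3Z)-3-(acetoxymethyl)-2,5-dioxopent-3-en-1-ylidene]-4-(2,2-dimethoxyethyl)-4-methyl-1,3-dioxolan-2-one | COC(OC)C[C@@]1(C)OC(=O)O/C1=C\C(=O)/C(COC(C)=O)=C\C=O | intermediate
12 | (2Z,6R)-6-hydroxy-8,8-dimethoxy-6-methyl-3,5-dioxo-2-(2-oxoethylidene)octyl acetate | COC(OC)C[C@@](C)(O)C(=O)CC(=O)/C(COC(C)=O)=C\C=O | intermediate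
13 | (2Z)-2-[(5R)-5-(2,2-dimethoxyethyl)-5-methyl-4-oxo-4,5-dihydrofuran-2-yl]-4-oxobut-2-en-1-yl acetate | COC(OC)C[C@@]1(C)OC(=CC1=O)/C(COC(C)=O)=C\C=O | intermediate
14 | methyl prop-2-ynoate | COC(=O)C#C | starting material
15 | methyl (2Z)-2-(hydroxymethyl)-3-iodoprop-2-enoate | COC(=O)/C(CO)=C\I | intermediate
16 | methyl (2Z,4R,5Z)-7-acetoxy-6-[(5R)-5-(2,2-dimethoxyethyl)-5-methyl-4-oxo-4,5-dihydrofuran-2-yl]-4-hydroxy-2-(hydroxymethyl)hepta-2,5-dienoate | COC(OC)C[C@@]1(C)OC(=CC1=O)/C(COC(C)=O)=C\[C@@H](O)/C=C(/CO)C(=O)OC | intermediate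
17 | (2Z)-2-[(5R)-5-(2,2-dimethoxyethyl)-5-methyl-4-oxo-4,5-dihydrofuran-2-yl]-3-[(2R)-4-(hydroxymethyl)-5-oxo-2,5-dihydrofuran-2-yl]prop-2-en-1-yl acetate | COC(OC)C[C@@]1(C)OC(=CC1=O)/C(COC(C)=O)=C\[C@H]1OC(=O)C(CO)=C1 | intermediate
18 | (2Z)-3-[(2R)-4-(bromomethyl)-5-oxo-2,5-dihydrofuran-2-yl]-2-[(5R)-5-(2,2-dimethoxyethyl)-5-methyl-4-oxo-4,5-dihydrofuran-2-yl]prop-2-en-1-yl acetate | COC(OC)C[C@@]1(C)OC(=CC1=O)/C(COC(C)=O)=C\[C@H]1OC(=O)C(CBr)=C1 | intermediate
19 | (2Z)-3-[(2R)-4-(bromomethyl)-5-oxo-2,5-dihydrofuran-2-yl]-2-[(5R)-5-methyl-4-oxo-5-(2-oxoethyl)-4,5-dihydrofuran-2-yl]prop-2-en-1-yl acetate | O=CC[C@@]1(C)OC(=CC1=O)/C(COC(C)=O)=C\[C@H]1OC(=O)C(CBr)=C1 | intermediate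
20 | (6R,7R,8S,10R)-15-acetoxy-8-hydroxy-1-oxo-3,10-epoxygermacra-2,4Z,11(13)-trien-12,6-olide | O[C@H]1C[C@@]2(C)OC(=CC2=O)/C(COC(C)=O)=C\[C@H]2OC(=O)C(=C)[C@H]12 | intermediate
21 | (6R,7R,8S,10R)-15-acetoxy-8-(2-methylprop-2-enoyloxy)-1-oxo-3,10-epoxygermacra-2,4Z,11(13)-trien-12,6-olide (CNP0179932.1) | C=C(C)C(=O)O[C@H]1C[C@@]2(C)OC(=CC2=O)/C(COC(C)=O)=C\[C@H]2OC(=O)C(=C)[C@H]12 | target

**Step count**
Total: 13 steps, including the one-step preparation of coupling partner 15.
Longest linear sequence: 9 steps (6 → 7 → 8 → 9 → 10 → 13 → 17 → 18 → 20 → 21; the branch from 1 is equally long).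

**Three steps most likely to fail**

Step 8 (the proposed new cycloisomerisation). The cyclic carbonate may hydrolyse sluggishly, the transient 1,3-diketone may condense through C2 with the cis C6 aldehyde, or silica may take off the acetal. The fallback is the classical amine route to 3(2H)-furanones. It sets out from ynone 10: conjugate addition of diethylamine (EtOH, 0 °C) gives the enaminone F1; any aminal formed at the C6 aldehyde reverts on work-up. Hydrolysis and cyclodehydration in buffered aqueous acetic acid (AcOH/NaOAc, THF–H2O, rt) release the amine and return the route at furanone 13.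

Step 10 (asymmetric alkenyl-chromium addition and lactonisation). Facial control at a β,β-disubstituted enal far from any stereocentre may be modest, and loss of alkene geometry in the alkenylchromium would block lactonisation. The fallback builds the butenolide by alkynylation instead. It sets out from 13 and methyl propiolate 14: dinuclear zinc ProPhenol-catalysed alkynylation (Me2Zn, the ProPhenol enantiomer that adds to the Si face, toluene, 0 °C) gives the propargylic alcohol F2. Semihydrogenation (H2, Pd/CaCO3 poisoned with Pb(OAc)2, quinoline) gives the cis-hydroxy enoate F3, which lactonises to the butenolide F4. Morita–Baylis–Hillman hydroxymethylation of F4 (aqueous formaldehyde, imidazole, THF) returns the route at 17.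

Step 12 (ring closure). The closure may suffer from ring strain, and the chair preference that sets C8 may be overridden by the conformation of the forming ring; the β-oxy aldehyde 19 must also be kept away from base. The fallback corrects C8 by C–O bond formation with inversion rather than repeating the allylation. It sets out from 18: if the same closure gives mainly the C8-epimeric alcohol F5, Mitsunobu esterification of F5 with methacrylic acid (PPh3, DIAD, THF, 0 °C) inverts C8 and gives 21 directly, rejoining the route at the target.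

**Further compounds**
F1 | step 8 | (2Z,4E,6R)-5-(diethylamino)-6-hydroxy-8,8-dimethoxy-6-methyl-3-oxo-2-(2-oxoethylidene)oct-4-en-1-yl acetate | COC(OC)C[C@@](C)(O)/C(N(CC)CC)=C\C(=O)/C(COC(C)=O)=C\C=O
F2 | step 10 | methyl (4R,5Z)-7-acetoxy-6-[(5R)-5-(2,2-dimethoxyethyl)-5-methyl-4-oxo-4,5-dihydrofuran-2-yl]-4-hydroxyhept-5-en-2-ynoate | COC(OC)C[C@@]1(C)OC(=CC1=O)/C(COC(C)=O)=C\[C@@H](O)C#CC(=O)OC
F3 | step 10 | methyl (2Z,4S,5Z)-7-acetoxy-6-[(5R)-5-(2,2-dimethoxyethyl)-5-methyl-4-oxo-4,5-dihydrofuran-2-yl]-4-hydroxyhepta-2,5-dienoate (C6 arranged in space as in 17) | COC(OC)C[C@@]1(C)OC(=CC1=O)/C(COC(C)=O)=C\[C@@H](O)/C=C\C(=O)OC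
F4 | step 10 | (2Z)-2-[(5R)-5-(2,2-dimethoxyethyl)-5-methyl-4-oxo-4,5-dihydrofuran-2-yl]-3-[(2S)-5-oxo-2,5-dihydrofuran-2-yl]prop-2-en-1-yl acetate (C6 arranged in space as in 17) | COC(OC)C[C@@]1(C)OC(=CC1=O)/C(COC(C)=O)=C\[C@H]1OC(=O)C=C1
F5 | step 12 | (6R,7R,8R,10R)-15-acetoxy-8-hydroxy-1-oxo-3,10-epoxygermacra-2,4Z,11(13)-trien-12,6-olide | O[C@@H]1C[C@@]2(C)OC(=CC2=O)/C(COC(C)=O)=C\[C@H]2OC(=O)C(=C)[C@H]12
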